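**Retrosynthetic overview**
- The target is reached by global desilylation of a protected 19-membered macrolactam. This macrocycle is the only ring built (the benzene ring is bought) and it is closed last.
- Ring closure forms C7–C8 by a chelation-controlled nickel-catalysed reductive alkyne–aldehyde macrocyclisation of a seco-ynal (new step). It sets C7 and the (E)-C8=C9 olefin.
- The seco-ynal comes from a copper-catalysed N-arylation joining a West fragment (aryl bromide, C8–C15, methyl-capped alkyne) to an East fragment (C1–C7 primary enamide).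
- West fragment: C14/C15 by catalytic asymmetric (Z)-crotylboration of the aryl aldehyde, C12 by asymmetric alkenylzinc addition, C10/C11 by SE2′ addition of a chiral allenylstannane to the α-methoxy aldehyde.
- East fragment: C6 from (R)-glycidol, (E)-C2=C3 by cross-metathesis with methyl methacrylate.

Assumption: the SMILES is read as the (6S,7S,10S,11R,12S,14S,15R) isomer in ansamycin numbering (C1 amide carbonyl to C15 benzylic carbinol), used below; (R)-TRIP, (+)-MIB, Cy2BH and (Z)-crotylboronic acid pinacol ester are taken as purchasable reagents.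

**Allenylstannane reagent**

Step 1
Reactants: 1 pent-3-yn-2-one
Product: 2 (S)-pent-3-yn-2-ol
Conditions: RuCl[(S,S)-TsDPEN](p-cymene) (0.5 mol%), i-PrOH, 25 °C
Reagents that add atoms: none
Why: Noyori asymmetric transfer hydrogenation of an alkynyl ketone; the (S,S)-catalyst delivers hydride to give the (S)-propargylic alcohol, with 2-propanol as hydrogen donor.

Step 2
Reactants: 2 (S)-pent-3-yn-2-ol
Product: 3 (S)-pent-3-yn-2-yl methanesulfonate
Conditions: MsCl, Et3N, CH2Cl2, −78 → 0 °C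
Reagents that add atoms: methanesulfonyl chloride, CS(=O)(=O)Cl
Why: O-sulfonylation of a secondary alcohol with retention at carbon.

Step 3
Reactants: 3 (S)-pent-3-yn-2-yl methanesulfonate
Product: 4 (aR)-tributyl(penta-2,3-dien-2-yl)stannane
Conditions: Bu3SnH, LiN(i-Pr)2, THF, 0 °C; CuBr·SMe2, −78 °C; then 3, −78 °C
Reagents that add atoms: tributyltin hydride, CCCC[SnH](CCCC)CCCC
Why: anti-SN2′ displacement of the propargylic mesylate by a stannylcopper reagent converts the (S)-centre into the (aR)-allene axis.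

**East fragment**

Step 4
Reactants: 5 (R)-glycidol
Product: 6 (S)-2-[(4-methoxybenzyloxy)methyl]oxirane
Conditions: NaH, 4-methoxybenzyl chloride, Bu4NI (cat.), THF/DMF, 0 → 23 °C
Reagents that add atoms: 4-methoxybenzyl chloride, COc1ccc(CCl)cc1
Why: Williamson etherification; the stereocentre is untouched and only the descriptor changes from R to S.

Step 5
Reactants: 6 (S)-2-[(4-methoxybenzyloxy)methyl]oxirane
Product: 7 (S)-1-(4-methoxybenzyloxy)hex-5-en-2-ol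
Conditions: allylMgBr, CuI (10 mol%), THF, −40 → 0 °C; aq. NH4Cl
Reagents that add atoms: allylmagnesium bromide, C=CC[Mg]Br
Why: copper-catalysed Grignard opening of the terminal epoxide at the unsubstituted carbon; C6 comes intact from the chiral pool.

Step 6
Reactants: 7 (S)-1-(4-methoxybenzyloxy)hex-5-en-2-ol
Product: 8 1-methoxy-4-({[(2S)-2-methoxyhex-5-en-1-yl]oxy}methyl)benzene
Conditions: NaH, MeI, THF, 0 → 23 °C
Reagents that add atoms: iodomethane, CI
Why: Williamson O-methylation installs the C6 methyl ether without touching the stereocentre.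

Step 7
Reactants: 8 1-methoxy-4-({[(2S)-2-methoxyhex-5-en-1-yl]oxy}methyl)benzene
Product: 9 methyl (2E,6S)-6-methoxy-7-(4-methoxybenzyloxy)-2-methylhept-2-enoate
Conditions: second-generation Hoveyda–Grubbs catalyst RuCl2(H2IMes)(=CH-C6H4-2-O-i-Pr) (5 mol%), methyl methacrylate (10 equiv), CH2Cl2, 40 °C
Reagents that add atoms: methyl methacrylate, C=C(C)C(=O)OC
Why: olefin cross-metathesis of a terminal alkene with excess methacrylate; thermodynamic control gives the (E)-trisubstituted enoate.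

Step 8
Reactants: 9 methyl (2E,6S)-6-methoxy-7-(4-methoxybenzyloxy)-2-methylhept-2-enoate
Product: 10 (2E,6S)-6-methoxy-7-(4-methoxybenzyloxy)-2-methylhept-2-enamide
Conditions: AlMe3, NH4Cl, toluene, 0 → 50 °C; dilute HCl work-up
Reagents that add atoms: ammonium chloride, [NH4+].[Cl-]
Why: Weinreb-type aluminium amide aminolysis converts the ester directly into the primary amide with the olefin geometry unchanged.

**West fragment**

Step 9
Reactants: 11 3-bromo-5-hydroxybenzaldehyde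
Product: 12 3-bromo-5-(triisopropylsilyloxy)benzaldehyde
Conditions: TIPSCl, imidazole, DMF, 23 °C
Reagents that add atoms: chlorotriisopropylsilane, CC(C)[Si](Cl)(C(C)C)C(C)C
Why: silylation of the phenol gives a base-tolerant, fluoride-labile ether.

Step 10
Reactants: 12 3-bromo-5-(triisopropylsilyloxy)benzaldehyde
Product: 14 (1R,2S)-1-[3-bromo-5-(triisopropylsilyloxy)phenyl]-2-methylbut-3-en-1-ol, via pinacol borate ester 13 (not isolated)
Conditions: (Z)-crotylboronic acid pinacol ester (1.3 equiv), (R)-TRIP (5 mol%), toluene, −30 °C; aqueous work-up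
Reagents that add atoms: (Z)-crotylboronic acid pinacol ester, C/C=C\CB1OC(C)(C)C(C)(C)O1
Why: chiral phosphoric acid-catalysed crotylboration through a closed chair transition state; the (Z)-boronate gives the syn C14-Me/C15-OH pair and (R)-TRIP directs attack to the Re face of the aryl aldehyde (15R,14S).

Step 11
Reactants: 14 (1R,2S)-1-[3-bromo-5-(triisopropylsilyloxy)phenyl]-2-methylbut-3-en-1-ol
Product: 15 [3-bromo-5-[(1R,2S)-1-(tert-butyldimethylsilyloxy)-2-methylbut-3-enyl]phenoxy]triisopropylsilane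
Conditions: TBSOTf, 2,6-lutidine, CH2Cl2, −78 → 0 °C
Reagents that add atoms: tert-butyldimethylsilyl trifluoromethanesulfonate, CC(C)(C)[Si](C)(C)OS(=O)(=O)C(F)(F)F
Why: silyl triflate protection of the hindered benzylic alcohol with a non-nucleophilic base.

Step 12
Reactants: 15 [3-bromo-5-[(1R,2S)-1-(tert-butyldimethylsilyloxy)-2-methylbut-3-enyl]phenoxy]triisopropylsilane
Product: 17 (3S,4R)-4-[3-bromo-5-(triisopropylsilyloxy)phenyl]-4-(tert-butyldimethylsilyloxy)-3-methylbutan-1-ol, via B-alkyl-9-borabicyclononane 16 (not isolated)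
Conditions: 9-BBN, THF, 0 → 23 °C; then aq. NaOAc, 30% H2O2, 0 °C
Reagents that add atoms: hydrogen peroxide, OO
Why: anti-Markovnikov hydroboration–oxidation of the terminal vinyl group gives the C12 primary alcohol; buffered oxidation spares the aryl silyl ether.

Step 13
Reactants: 17 (3S,4R)-4-[3-bromo-5-(triisopropylsilyloxy)phenyl]-4-(tert-butyldimethylsilyloxy)-3-methylbutan-1-ol
Product: 18 (3S,4R)-4-[3-bromo-5-(triisopropylsilyloxy)phenyl]-4-(tert-butyldimethylsilyloxy)-3-methylbutanal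
Conditions: TEMPO (10 mol%), PhI(OAc)2, CH2Cl2, 23 °C
Reagents that add atoms: none
Why: oxoammonium-catalysed oxidation of the primary alcohol stops at the aldehyde.

Step 14
Reactants: 18 (3S,4R)-4-[3-bromo-5-(triisopropylsilyloxy)phenyl]-4-(tert-butyldimethylsilyloxy)-3-methylbutanal
Product: 19 (1R,2S,4S,5E)-1-[3-bromo-5-(triisopropylsilyloxy)phenyl]-1-(tert-butyldimethylsilyloxy)-2-methyldec-5-en-4-ol
Conditions: hex-1-yne, Cy2BH, toluene, 0 → 23 °C; Et2Zn, (+)-MIB (5 mol%), −78 °C; then 18, −10 °C; aq. NH4Cl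
Reagents that add atoms: hex-1-yne, CCCCC#C
Why: Oppolzer-type catalytic asymmetric alkenylzinc addition (alkyne hydroboration, boron-to-zinc transmetalation); the amino-alkoxide zinc catalyst derived from (+)-MIB delivers the alkenyl group to the Re face, setting C12 (S) under catalyst control.

Step 15
Reactants: 19 (1R,2S,4S,5E)-1-[3-bromo-5-(triisopropylsilyloxy)phenyl]-1-(tert-butyldimethylsilyloxy)-2-methyldec-5-en-4-ol
Product: 20 [3-bromo-5-[(1R,2S,4S,5E)-1-(tert-butyldimethylsilyloxy)-4-methoxy-2-methyldec-5-enyl]phenoxy]triisopropylsilane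
Conditions: Me3OBF4, 1,8-bis(dimethylamino)naphthalene, 4 Å MS, CH2Cl2, 0 → 23 °C
Reagents that add atoms: trimethyloxonium tetrafluoroborate, C[O+](C)C.F[B-](F)(F)F
Why: Meerwein O-methylation under non-basic conditions installs the C12 methyl ether without silyl migration or allylic transposition.

Step 16
Reactants: 20 [3-bromo-5-[(1R,2S,4S,5E)-1-(tert-butyldimethylsilyloxy)-4-methoxy-2-methyldec-5-enyl]phenoxy]triisopropylsilane
Product: 22 (2S,4S,5R)-5-[3-bromo-5-(triisopropylsilyloxy)phenyl]-5-(tert-butyldimethylsilyloxy)-2-methoxy-4-methylpentanal, via secondary ozonide 21 (not isolated)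
Conditions: O3, CH2Cl2, −78 °C; then PPh3, −78 → 23 °C
Reagents that add atoms: ozone, [O-][O+]=O
Why: ozonolysis with reductive work-up cleaves the disubstituted olefin to the C11 α-methoxy aldehyde, which is used at once to avoid epimerisation at C12.

Step 17
Reactants: 22 (2S,4S,5R)-5-[3-bromo-5-(triisopropylsilyloxy)phenyl]-5-(tert-butyldimethylsilyloxy)-2-methoxy-4-methylpentanal; 4 (aR)-tributyl(penta-2,3-dien-2-yl)stannane
Product: 23 (1R,2S,4S,5R,6S)-1-[3-bromo-5-(triisopropylsilyloxy)phenyl]-1-(tert-butyldimethylsilyloxy)-4-methoxy-2,6-dimethylnon-7-yn-5-ol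
Conditions: BF3·OEt2 (1.5 equiv), CH2Cl2, −78 °C; aq. NaHCO3
Reagents that add atoms: none
Why: Marshall SE2′ addition of a chiral allenylstannane through an open transition state; anti-SE2′ transfers the allene axis to C10 (S), the syn Me/OH topology and Felkin–Anh attack anti to the α-methoxy group (matched pair) set C11 (R), and the methyl-capped alkyne is delivered directly.

Step 18
Reactants: 23 (1R,2S,4S,5R,6S)-1-[3-bromo-5-(triisopropylsilyloxy)phenyl]-1-(tert-butyldimethylsilyloxy)-4-methoxy-2,6-dimethylnon-7-yn-5-ol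
Product: 24 [3-bromo-5-[(1R,2S,4S,5R,6S)-1,5-bis(tert-butyldimethylsilyloxy)-4-methoxy-2,6-dimethylnon-7-ynyl]phenoxy]triisopropylsilane
Conditions: TBSOTf, 2,6-lutidine, CH2Cl2, 0 → 23 °C
Reagents that add atoms: tert-butyldimethylsilyl trifluoromethanesulfonate, CC(C)(C)[Si](C)(C)OS(=O)(=O)C(F)(F)F
Why: silyl triflate protection of the hindered C11 alcohol completes the West fragment.

**Fragment union and endgame**

Step 19
Reactants: 24 [3-bromo-5-[(1R,2S,4S,5R,6S)-1,5-bis(tert-butyldimethylsilyloxy)-4-methoxy-2,6-dimethylnon-7-ynyl]phenoxy]triisopropylsilane; 10 (2E,6S)-6-methoxy-7-(4-methoxybenzyloxy)-2-methylhept-2-enamide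
Product: 25 (2E,6S)-N-[3-[(1R,2S,4S,5R,6S)-1,5-bis(tert-butyldimethylsilyloxy)-4-methoxy-2,6-dimethylnon-7-ynyl]-5-(triisopropylsilyloxy)phenyl]-6-methoxy-7-(4-methoxybenzyloxy)-2-methylhept-2-enamide
Conditions: CuI (20 mol%), trans-N,N′-dimethylcyclohexane-1,2-diamine (40 mol%), K2CO3, toluene, 105 °C
Reagents that add atoms: none
Why: Goldberg-type copper/diamine-catalysed N-arylation of a primary amide with an unhindered aryl bromide forms the anilide C–N bond without a nitrogen protecting group.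

Step 20
Reactants: 25 (2E,6S)-N-[3-[(1R,2S,4S,5R,6S)-1,5-bis(tert-butyldimethylsilyloxy)-4-methoxy-2,6-dimethylnon-7-ynyl]-5-(triisopropylsilyloxy)phenyl]-6-methoxy-7-(4-methoxybenzyloxy)-2-methylhept-2-enamide
Product: 26 (2E,6S)-N-[3-[(1R,2S,4S,5R,6S)-1,5-bis(tert-butyldimethylsilyloxy)-4-methoxy-2,6-dimethylnon-7-ynyl]-5-(triisopropylsilyloxy)phenyl]-7-hydroxy-6-methoxy-2-methylhept-2-enamide
Conditions: DDQ, CH2Cl2/pH 7 phosphate buffer (10:1), 0 °C
Reagents that add atoms: none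
Why: oxidative cleavage of the 4-methoxybenzyl ether by hydride abstraction is orthogonal to the silyl ethers, alkyne and enamide.

Step 21
Reactants: 26 (2E,6S)-N-[3-[(1R,2S,4S,5R,6S)-1,5-bis(tert-butyldimethylsilyloxy)-4-methoxy-2,6-dimethylnon-7-ynyl]-5-(triisopropylsilyloxy)phenyl]-7-hydroxy-6-methoxy-2-methylhept-2-enamide
Product: 27 (2E,6S)-N-[3-[(1R,2S,4S,5R,6S)-1,5-bis(tert-butyldimethylsilyloxy)-4-methoxy-2,6-dimethylnon-7-ynyl]-5-(triisopropylsilyloxy)phenyl]-6-methoxy-2-methyl-7-oxohept-2-enamide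
Conditions: Dess–Martin periodinane, CH2Cl2, 0 → 23 °C
Reagents that add atoms: none
Why: Dess–Martin oxidation gives the α-methoxy aldehyde under neutral conditions without epimerising C6.

Step 22
Reactants: 27 (2E,6S)-N-[3-[(1R,2S,4S,5R,6S)-1,5-bis(tert-butyldimethylsilyloxy)-4-methoxy-2,6-dimethylnon-7-ynyl]-5-(triisopropylsilyloxy)phenyl]-6-methoxy-2-methyl-7-oxohept-2-enamide
Product: 28 (4E,8S,9S,10E,12S,13R,14S,16S,17R)-13,17-bis(tert-butyldimethylsilyloxy)-8,14-dimethoxy-4,10,12,16-tetramethyl-9-(triethylsilyloxy)-20-(triisopropylsilyloxy)-2-azabicyclo[16.3.1]docosa-1(22),4,10,18,20-pentaen-3-one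
Conditions: Ni(cod)2 (20 mol%), IMes (1,3-dimesitylimidazol-2-ylidene, 20 mol%), Et3SiH (5 equiv), MgBr2·OEt2 (2 equiv), toluene/THF (10:1), 2 mM, syringe-pump addition of 27 over 8 h, 25 °C
Reagents that add atoms: triethylsilane, CC[SiH](CC)CC
Why: Proposed new method: a chelation-controlled nickel-catalysed reductive alkyne–aldehyde macrocyclisation, in which MgBr2 ties the C7 carbonyl and C6 methoxy oxygens into a five-membered chelate, IMes-ligated zerovalent nickel (a small carbene, so C–C bond formation occurs at the methyl-bearing alkyne carbon remote from the α-branched C10) undergoes oxidative cyclisation with the Lewis-acid-activated aldehyde on the chelate face opposite C5 to give the 6,7-syn (7S) oxanickelacycle, and Si–H σ-bond metathesis followed by C–H reductive elimination delivers the (E)-C8=C9 olefin (cis addition of H and C7 across the alkyne) as its O-triethylsilyl ether while closing the 19-membered ring; the closest known reaction type is the nickel/N-heterocyclic carbene/silane (or nickel/phosphine/triethylborane) reductive coupling and macrocyclisation of alkynes with aldehydes, which with α-alkoxy aldehydes gives the Felkin 1,2-anti product, and Lewis-acid acceleration of nickel oxidative cyclisation is established, but a chelating Lewis acid used to reverse the facial sense has not been shown.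

Step 23
Reactants: 28 (4E,8S,9S,10E,12S,13R,14S,16S,17R)-13,17-bis(tert-butyldimethylsilyloxy)-8,14-dimethoxy-4,10,12,16-tetramethyl-9-(triethylsilyloxy)-20-(triisopropylsilyloxy)-2-azabicyclo[16.3.1]docosa-1(22),4,10,18,20-pentaen-3-one
Product: 29 (4E,8S,9S,10E,12S,13R,14S,16S,17R)-9,13,17,20-tetrahydroxy-8,14-dimethoxy-4,10,12,16-tetramethyl-2-azabicyclo[16.3.1]docosa-1(22),4,10,18,20-pentaen-3-one (target CNP0366451.1)
Conditions: HF·pyridine, pyridine, THF, 0 → 40 °C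
Reagents that add atoms: none
Why: fluoride-driven global desilylation removes all four silyl ethers; the pyridine buffer avoids ionisation of the allylic C7 and benzylic C15 alcohols, and no stereocentre is touched.

**Compound list**

1 | pent-3-yn-2-one | CC#CC(C)=O | starting material
2 | (S)-pent-3-yn-2-ol | C[C@H](O)C#CC | intermediate
3 | (S)-pent-3-yn-2-yl methanesulfonate | C[C@H](OS(C)(=O)=O)C#CC | intermediate
4 | (aR)-tributyl(penta-2,3-dien-2-yl)stannane, the (M)-allene | CC([Sn](CCCC)(CCCC)CCCC)=[C@@]=C([H])C | intermediate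
5 | (R)-glycidol, (R)-oxiran-2-ylmethanol | C1[C@H](O1)CO | starting material
6 | (S)-2-[(4-methoxybenzyloxy)methyl]oxirane | C1[C@H](O1)COCc2ccc(OC)cc2 | intermediate
7 | (S)-1-(4-methoxybenzyloxy)hex-5-en-2-ol | C=CCC[C@H](O)COCc1ccc(OC)cc1 | intermediate
8 | 1-methoxy-4-({[(2S)-2-methoxyhex-5-en-1-yl]oxy}methyl)benzene | C=CCC[C@H](OC)COCc1ccc(OC)cc1 | intermediate
9 | methyl (2E,6S)-6-methoxy-7-(4-methoxybenzyloxy)-2-methylhept-2-enoate | COC(=O)/C(C)=C/CC[C@H](OC)COCc1ccc(OC)cc1 | intermediate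
10 | (2E,6S)-6-methoxy-7-(4-methoxybenzyloxy)-2-methylhept-2-enamide (East fragment) | NC(=O)/C(C)=C/CC[C@H](OC)COCc1ccc(OC)cc1 | intermediate
11 | 3-bromo-5-hydroxybenzaldehyde | O=Cc1cc(O)cc(Br)c1 | starting material
12 | 3-bromo-5-(triisopropylsilyloxy)benzaldehyde | O=Cc1cc(Br)cc(O[Si](C(C)C)(C(C)C)C(C)C)c1 | intermediate
13 | 2-[(1R,2S)-1-[3-bromo-5-(triisopropylsilyloxy)phenyl]-2-methylbut-3-enyloxy]-4,4,5,5-tetramethyl-1,3,2-dioxaborolane | C=C[C@H](C)[C@@H](OB1OC(C)(C)C(C)(C)O1)c1cc(Br)cc(O[Si](C(C)C)(C(C)C)C(C)C)c1 | intermediate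
14 | (1R,2S)-1-[3-bromo-5-(triisopropylsilyloxy)phenyl]-2-methylbut-3-en-1-ol | C=C[C@H](C)[C@@H](O)c1cc(Br)cc(O[Si](C(C)C)(C(C)C)C(C)C)c1 | intermediate
15 | [3-bromo-5-[(1R,2S)-1-(tert-butyldimethylsilyloxy)-2-methylbut-3-enyl]phenoxy]triisopropylsilane | C=C[C@H](C)[C@@H](O[Si](C)(C)C(C)(C)C)c1cc(Br)cc(O[Si](C(C)C)(C(C)C)C(C)C)c1 | intermediate
16 | 9-[(3S,4R)-4-[3-bromo-5-(triisopropylsilyloxy)phenyl]-4-(tert-butyldimethylsilyloxy)-3-methylbutyl]-9-borabicyclo[3.3.1]nonane | B1(CC[C@H](C)[C@@H](O[Si](C)(C)C(C)(C)C)c2cc(Br)cc(O[Si](C(C)C)(C(C)C)C(C)C)c2)C2CCCC1CCC2 | intermediate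
17 | (3S,4R)-4-[3-bromo-5-(triisopropylsilyloxy)phenyl]-4-(tert-butyldimethylsilyloxy)-3-methylbutan-1-ol | OCC[C@H](C)[C@@H](O[Si](C)(C)C(C)(C)C)c1cc(Br)cc(O[Si](C(C)C)(C(C)C)C(C)C)c1 | intermediate
18 | (3S,4R)-4-[3-bromo-5-(triisopropylsilyloxy)phenyl]-4-(tert-butyldimethylsilyloxy)-3-methylbutanal | O=CC[C@H](C)[C@@H](O[Si](C)(C)C(C)(C)C)c1cc(Br)cc(O[Si](C(C)C)(C(C)C)C(C)C)c1 | intermediate
19 | (1R,2S,4S,5E)-1-[3-bromo-5-(triisopropylsilyloxy)phenyl]-1-(tert-butyldimethylsilyloxy)-2-methyldec-5-en-4-ol | CCCC/C=C/[C@@H](O)C[C@H](C)[C@@H](O[Si](C)(C)C(C)(C)C)c1cc(Br)cc(O[Si](C(C)C)(C(C)C)C(C)C)c1 | intermediate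
20 | [3-bromo-5-[(1R,2S,4S,5E)-1-(tert-butyldimethylsilyloxy)-4-methoxy-2-methyldec-5-enyl]phenoxy]triisopropylsilane | CCCC/C=C/[C@@H](OC)C[C@H](C)[C@@H](O[Si](C)(C)C(C)(C)C)c1cc(Br)cc(O[Si](C(C)C)(C(C)C)C(C)C)c1 | intermediate
21 | secondary ozonide of 20: 3-butyl-5-[(1S,3S,4R)-4-[3-bromo-5-(triisopropylsilyloxy)phenyl]-4-(tert-butyldimethylsilyloxy)-1-methoxy-3-methylbutyl]-1,2,4-trioxolane (mixture at the two ring carbons) | CCCCC1OC(OO1)[C@@H](OC)C[C@H](C)[C@@H](O[Si](C)(C)C(C)(C)C)c1cc(Br)cc(O[Si](C(C)C)(C(C)C)C(C)C)c1 | intermediate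
22 | (2S,4S,5R)-5-[3-bromo-5-(triisopropylsilyloxy)phenyl]-5-(tert-butyldimethylsilyloxy)-2-methoxy-4-methylpentanal | O=C[C@@H](OC)C[C@H](C)[C@@H](O[Si](C)(C)C(C)(C)C)c1cc(Br)cc(O[Si](C(C)C)(C(C)C)C(C)C)c1 | intermediate
23 | (1R,2S,4S,5R,6S)-1-[3-bromo-5-(triisopropylsilyloxy)phenyl]-1-(tert-butyldimethylsilyloxy)-4-methoxy-2,6-dimethylnon-7-yn-5-ol | CC#C[C@H](C)[C@@H](O)[C@@H](OC)C[C@H](C)[C@@H](O[Si](C)(C)C(C)(C)C)c1cc(Br)cc(O[Si](C(C)C)(C(C)C)C(C)C)c1 | intermediate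
24 | [3-bromo-5-[(1R,2S,4S,5R,6S)-1,5-bis(tert-butyldimethylsilyloxy)-4-methoxy-2,6-dimethylnon-7-ynyl]phenoxy]triisopropylsilane (West fragment) | CC#C[C@H](C)[C@@H](O[Si](C)(C)C(C)(C)C)[C@@H](OC)C[C@H](C)[C@@H](O[Si](C)(C)C(C)(C)C)c1cc(Br)cc(O[Si](C(C)C)(C(C)C)C(C)C)c1 | intermediate
25 | (2E,6S)-N-[3-[(1R,2S,4S,5R,6S)-1,5-bis(tert-butyldimethylsilyloxy)-4-methoxy-2,6-dimethylnon-7-ynyl]-5-(triisopropylsilyloxy)phenyl]-6-methoxy-7-(4-methoxybenzyloxy)-2-methylhept-2-enamide | CC#C[C@H](C)[C@@H](O[Si](C)(C)C(C)(C)C)[C@@H](OC)C[C@H](C)[C@@H](O[Si](C)(C)C(C)(C)C)c1cc(NC(=O)/C(C)=C/CC[C@H](OC)COCc2ccc(OC)cc2)cc(O[Si](C(C)C)(C(C)C)C(C)C)c1 | intermediate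
26 | (2E,6S)-N-[3-[(1R,2S,4S,5R,6S)-1,5-bis(tert-butyldimethylsilyloxy)-4-methoxy-2,6-dimethylnon-7-ynyl]-5-(triisopropylsilyloxy)phenyl]-7-hydroxy-6-methoxy-2-methylhept-2-enamide | CC#C[C@H](C)[C@@H](O[Si](C)(C)C(C)(C)C)[C@@H](OC)C[C@H](C)[C@@H](O[Si](C)(C)C(C)(C)C)c1cc(NC(=O)/C(C)=C/CC[C@H](OC)CO)cc(O[Si](C(C)C)(C(C)C)C(C)C)c1 | intermediate
27 | (2E,6S)-N-[3-[(1R,2S,4S,5R,6S)-1,5-bis(tert-butyldimethylsilyloxy)-4-methoxy-2,6-dimethylnon-7-ynyl]-5-(triisopropylsilyloxy)phenyl]-6-methoxy-2-methyl-7-oxohept-2-enamide (seco-ynal) | CC#C[C@H](C)[C@@H](O[Si](C)(C)C(C)(C)C)[C@@H](OC)C[C@H](C)[C@@H](O[Si](C)(C)C(C)(C)C)c1cc(NC(=O)/C(C)=C/CC[C@H](OC)C=O)cc(O[Si](C(C)C)(C(C)C)C(C)C)c1 | intermediate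
28 | (4E,8S,9S,10E,12S,13R,14S,16S,17R)-13,17-bis(tert-butyldimethylsilyloxy)-8,14-dimethoxy-4,10,12,16-tetramethyl-9-(triethylsilyloxy)-20-(triisopropylsilyloxy)-2-azabicyclo[16.3.1]docosa-1(22),4,10,18,20-pentaen-3-one | CO[C@H]1C[C@H](C)[C@@H](O[Si](C)(C)C(C)(C)C)c2cc(O[Si](C(C)C)(C(C)C)C(C)C)cc(c2)NC(=O)/C(C)=C/CC[C@H](OC)[C@@H](O[Si](CC)(CC)CC)/C(C)=C/[C@H](C)[C@H]1O[Si](C)(C)C(C)(C)C | intermediate
29 | (4E,8S,9S,10E,12S,13R,14S,16S,17R)-9,13,17,20-tetrahydroxy-8,14-dimethoxy-4,10,12,16-tetramethyl-2-azabicyclo[16.3.1]docosa-1(22),4,10,18,20-pentaen-3-one | CO[C@H]1C[C@H](C)[C@@H](O)c2cc(O)cc(c2)NC(=O)/C(C)=C/CC[C@H](OC)[C@@H](O)/C(C)=C/[C@H](C)[C@H]1O | target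

**Totals**

Total step count: 23. Longest linear sequence: 15 steps (steps 9–23, from 11).

**Three steps most likely to fail**

Step 17 (allenylstannane addition). The α-methoxy aldehyde is labile and the result depends on matched double stereodifferentiation. The fallback sets out from 22 and comes back at 24. Brown (Z)-crotylboration of 22 ((Z)-but-2-ene, n-BuLi, KOt-Bu, (+)-Ipc2BOMe, BF3·OEt2, −78 °C; ethanolamine work-up) reinforces Felkin attack and gives the syn,anti homoallylic alcohol (1R,2S,4S,5R,6S)-1-[3-bromo-5-(triisopropylsilyloxy)phenyl]-1-(tert-butyldimethylsilyloxy)-4-methoxy-2,6-dimethyloct-7-en-5-ol F1. TBSOTf/2,6-lutidine gives its 5-O-silyl ether F2. Ozonolysis (O3; PPh3) gives the aldehyde (2R,3R,4S,6S,7R)-7-[3-bromo-5-(triisopropylsilyloxy)phenyl]-3,7-bis(tert-butyldimethylsilyloxy)-4-methoxy-2,6-dimethylheptanal F3. Colvin homologation (Me3SiCHN2, LiN(i-Pr)2, THF, −78 → 0 °C) gives the terminal alkyne F4. Deprotonation with LiN(i-Pr)2 (which does not exchange the aryl bromide) and MeI at −78 °C methylates F4 to 24.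

Step 19 (intermolecular copper-catalysed N-arylation). The coupling of a hindered enamide at 105 °C may be sluggish, and carbonate may cleave the aryl silyl ether. The fallback sets out from 24 and 9 and comes back at 25. Palladium-catalysed amination of 24 with benzophenone imine (Pd2(dba)3, rac-BINAP, Cs2CO3, toluene, 90 °C) gives the N-aryl diphenylmethanimine F5, and aqueous citric acid in THF hydrolyses it to the aniline F6. Saponification of 9 (LiOH, THF/MeOH/H2O) gives (2E,6S)-6-methoxy-7-(4-methoxybenzyloxy)-2-methylhept-2-enoic acid F7, which 1-chloro-N,N,2-trimethylprop-1-en-1-amine converts into the acid chloride F8. Acylation of F6 with F8 (pyridine, CH2Cl2, 0 °C) gives 25.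

Step 22 (the proposed chelation-controlled nickel macrocyclisation). It is untested: C7 selectivity may revert to Felkin, and the enamide or macrocyclic strain may interfere. The fallback uses known chemistry, sets out from 9 and 24 and comes back at 28. DDQ unmasks 9 to methyl (2E,6S)-7-hydroxy-6-methoxy-2-methylhept-2-enoate F9, and Dess–Martin oxidation gives methyl (2E,6S)-6-methoxy-2-methyl-7-oxohept-2-enoate F10. Hydrozirconation of 24 (Cp2Zr(H)Cl, THF, 50 °C) places zirconium on the methyl-bearing carbon to give the (E)-alkenylzirconocene chloride F11. Me2Zn (toluene, −65 °C) transmetalates it to the alkenyl(methyl)zinc F12, which adds to F10 under chelation control (−65 → 0 °C) to give the 6,7-syn (E)-allylic alcohol F13. TESOTf/2,6-lutidine gives the 7-O-triethylsilyl ether F14. AlMe3/NH4Cl aminolysis gives the primary amide F15. Intramolecular copper-catalysed aryl amidation (CuI, N,N′-dimethylethylenediamine, K2CO3, toluene, 100 °C, 2 mM) closes the macrolactam to 28.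

Further compounds
F1 | step 17 | (1R,2S,4S,5R,6S)-1-[3-bromo-5-(triisopropylsilyloxy)phenyl]-1-(tert-butyldimethylsilyloxy)-4-methoxy-2,6-dimethyloct-7-en-5-ol | C=C[C@H](C)[C@@H](O)[C@@H](OC)C[C@H](C)[C@@H](O[Si](C)(C)C(C)(C)C)c1cc(Br)cc(O[Si](C(C)C)(C(C)C)C(C)C)c1
F2 | step 17 | [3-bromo-5-[(1R,2S,4S,5R,6S)-1,5-bis(tert-butyldimethylsilyloxy)-4-methoxy-2,6-dimethyloct-7-enyl]phenoxy]triisopropylsilane | C=C[C@H](C)[C@@H](O[Si](C)(C)C(C)(C)C)[C@@H](OC)C[C@H](C)[C@@H](O[Si](C)(C)C(C)(C)C)c1cc(Br)cc(O[Si](C(C)C)(C(C)C)C(C)C)c1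
F3 | step 17 | (2R,3R,4S,6S,7R)-7-[3-bromo-5-(triisopropylsilyloxy)phenyl]-3,7-bis(tert-butyldimethylsilyloxy)-4-methoxy-2,6-dimethylheptanal | O=C[C@H](C)[C@@H](O[Si](C)(C)C(C)(C)C)[C@@H](OC)C[C@H](C)[C@@H](O[Si](C)(C)C(C)(C)C)c1cc(Br)cc(O[Si](C(C)C)(C(C)C)C(C)C)c1
F4 | step 17 | [3-bromo-5-[(1R,2S,4S,5R,6S)-1,5-bis(tert-butyldimethylsilyloxy)-4-methoxy-2,6-dimethyloct-7-ynyl]phenoxy]triisopropylsilane | C#C[C@H](C)[C@@H](O[Si](C)(C)C(C)(C)C)[C@@H](OC)C[C@H](C)[C@@H](O[Si](C)(C)C(C)(C)C)c1cc(Br)cc(O[Si](C(C)C)(C(C)C)C(C)C)c1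
F5 | step 19 | N-[3-[(1R,2S,4S,5R,6S)-1,5-bis(tert-butyldimethylsilyloxy)-4-methoxy-2,6-dimethylnon-7-ynyl]-5-(triisopropylsilyloxy)phenyl]-1,1-diphenylmethanimine | CC#C[C@H](C)[C@@H](O[Si](C)(C)C(C)(C)C)[C@@H](OC)C[C@H](C)[C@@H](O[Si](C)(C)C(C)(C)C)c1cc(N=C(c2ccccc2)c2ccccc2)cc(O[Si](C(C)C)(C(C)C)C(C)C)c1
F6 | step 19 | 3-[(1R,2S,4S,5R,6S)-1,5-bis(tert-butyldimethylsilyloxy)-4-methoxy-2,6-dimethylnon-7-ynyl]-5-(triisopropylsilyloxy)aniline | CC#C[C@H](C)[C@@H](O[Si](C)(C)C(C)(C)C)[C@@H](OC)C[C@H](C)[C@@H](O[Si](C)(C)C(C)(C)C)c1cc(N)cc(O[Si](C(C)C)(C(C)C)C(C)C)c1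
F7 | step 19 | (2E,6S)-6-methoxy-7-(4-methoxybenzyloxy)-2-methylhept-2-enoic acid | OC(=O)/C(C)=C/CC[C@H](OC)COCc1ccc(OC)cc1
F8 | step 19 | (2E,6S)-6-methoxy-7-(4-methoxybenzyloxy)-2-methylhept-2-enoyl chloride | ClC(=O)/C(C)=C/CC[C@H](OC)COCc1ccc(OC)cc1
F9 | step 22 | methyl (2E,6S)-7-hydroxy-6-methoxy-2-methylhept-2-enoate | COC(=O)/C(C)=C/CC[C@H](OC)CO
F10 | step 22 | methyl (2E,6S)-6-methoxy-2-methyl-7-oxohept-2-enoate | COC(=O)/C(C)=C/CC[C@H](OC)C=O
F11 | step 22 | chlorobis(cyclopentadienyl)[(2E,4S,5R,6S,8S,9R)-9-[3-bromo-5-(triisopropylsilyloxy)phenyl]-5,9-bis(tert-butyldimethylsilyloxy)-6-methoxy-4,8-dimethylnon-2-en-2-yl]zirconium | C/C(=C\[C@H](C)[C@@H](O[Si](C)(C)C(C)(C)C)[C@@H](OC)C[C@H](C)[C@@H](O[Si](C)(C)C(C)(C)C)c1cc(Br)cc(O[Si](C(C)C)(C(C)C)C(C)C)c1)[Zr](Cl)(C1C=CC=C1)C1C=CC=C1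
F12 | step 22 | [(2E,4S,5R,6S,8S,9R)-9-[3-bromo-5-(triisopropylsilyloxy)phenyl]-5,9-bis(tert-butyldimethylsilyloxy)-6-methoxy-4,8-dimethylnon-2-en-2-yl](methyl)zinc | C/C(=C\[C@H](C)[C@@H](O[Si](C)(C)C(C)(C)C)[C@@H](OC)C[C@H](C)[C@@H](O[Si](C)(C)C(C)(C)C)c1cc(Br)cc(O[Si](C(C)C)(C(C)C)C(C)C)c1)[Zn]C
F13 | step 22 | methyl (2E,6S,7S,8E,10S,11R,12S,14S,15R)-15-[3-bromo-5-(triisopropylsilyloxy)phenyl]-11,15-bis(tert-butyldimethylsilyloxy)-7-hydroxy-6,12-dimethoxy-2,8,10,14-tetramethylpentadeca-2,8-dienoate | COC(=O)/C(C)=C/CC[C@H](OC)[C@@H](O)/C(C)=C/[C@H](C)[C@@H](O[Si](C)(C)C(C)(C)C)[C@@H](OC)C[C@H](C)[C@@H](O[Si](C)(C)C(C)(C)C)c1cc(Br)cc(O[Si](C(C)C)(C(C)C)C(C)C)c1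
F14 | step 22 | methyl (2E,6S,7S,8E,10S,11R,12S,14S,15R)-15-[3-bromo-5-(triisopropylsilyloxy)phenyl]-11,15-bis(tert-butyldimethylsilyloxy)-6,12-dimethoxy-2,8,10,14-tetramethyl-7-(triethylsilyloxy)pentadeca-2,8-dienoate | COC(=O)/C(C)=C/CC[C@H](OC)[C@@H](O[Si](CC)(CC)CC)/C(C)=C/[C@H](C)[C@@H](O[Si](C)(C)C(C)(C)C)[C@@H](OC)C[C@H](C)[C@@H](O[Si](C)(C)C(C)(C)C)c1cc(Br)cc(O[Si](C(C)C)(C(C)C)C(C)C)c1
F15 | step 22 | (2E,6S,7S,8E,10S,11R,12S,14S,15R)-15-[3-bromo-5-(triisopropylsilyloxy)phenyl]-11,15-bis(tert-butyldimethylsilyloxy)-6,12-dimethoxy-2,8,10,14-tetramethyl-7-(triethylsilyloxy)pentadeca-2,8-dienamide | NC(=O)/C(C)=C/CC[C@H](OC)[C@@H](O[Si](CC)(CC)CC)/C(C)=C/[C@H](C)[C@@H](O[Si](C)(C)C(C)(C)C)[C@@H](OC)C[C@H](C)[C@@H](O[Si](C)(C)C(C)(C)C)c1cc(Br)cc(O[Si](C(C)C)(C(C)C)C(C)C)c1
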